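The data come from a simulation for substances that don't exist, noise included.

Two questions stand on one flask, with three earlier runs behind it.

| flask | free monomer | protic impurity | initiator | remark | time |
|---|---|---|---|---|---|
| Sunday's | 1.5 M | 1.5 M | 66 mM | run made earlier |  |
| Thursday's | 2.2 M | 1.5 M | 66 mM | run made earlier |  |
| Saturday's | 3 M | 1.5 M | 99 mM | run made earlier |  |
| flask | 3.0 M | 1.50 M | 66 mM |  | 8.0 min |

- Sunday's (time / min: monomer in chains / %, free monomer / %): 0.667: 5.0, 86.2; 1.33: 9.5, 74.9; 3.00: 20.5, 51.5; 8.00: 37.0, 17.4
- Thursday's (time / min: monomer in chains / %, free monomer / %): 2.00: 15.1, 64.1; 4.00: 26.5, 41.4; 6.00: 34.2, 27.4; 8.00: 39.3, 18.4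
- Saturday's (time / min: monomer in chains / %, free monomer / %): 0.667: 6.7, 83.8; 1.33: 15.4, 69.6; 3.00: 31.1, 44.9; 8.00: 51.8, 13.3

(scatter of a reading: 0.5 percentage points)

* average number of monomer units in a chain (chains begun, living or dead) at 8.0 min
* part of the free monomer that has reacted at 8.0 min

- the average divides the monomer in chains by the number of chains begun, living and dead together
- the earlier runs do not show the number of chains; that part of a forecast is a guess

At the last reading, Saturday's run, with 1.50 times Thursday's initiator and a larger charge of free monomer, holds 51.8% of its charge in chains against Thursday's 39.3%. Yet its free monomer stands at 13.3% against 18.4%, so chains have grown 1.32 times while monomer consumed has grown 1.06 times.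

The reckoning here freezes the number of growing chains at the initiator charge, which makes the uptake into chains pseudo-first-order. Between Thursday's readings at 4.00 min and 8.00 min free monomer has a logarithmic mean of 28.4%, and chains gain 12.8%. That gives 8.86 min, the chain time constant: free monomer divided by its rate of entering chains, at 66 mM of initiator. Saturday's last two readings, scaled to that initiator, give 9.41 min. Monomer in neither column is 34.9% on Saturday, less than Thursday's 42.3%.

The flask has Thursday's initiator. Thursday's share in chains with one chain per initiator, a guess, gives my average of 17.9. The forecast says 17 and 80.5%: “Transfer would add chains, so I shade lower; this is a guess.”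

The flask gives 18.5 and 79.6%, both within the forecast's margin.

    free monomer + initiator → living end + monomer in chains (k = 0.0140 M⁻¹ s⁻¹)
    free monomer + living end → monomer in chains + living end, rate k2*[living end]*[free monomer] (k = 0.0280 M⁻¹ s⁻¹)
    free monomer → uncatalysed product (k = 3.30 × 10⁻⁴ s⁻¹)
    protic impurity + free monomer → quenched substrate (k = 0.00140 M⁻¹ s⁻¹)

In the flask the living end stands at 0.0659 M at 4.00 min and 0.0660 M at 8.00 min. Free monomer falls from 42.8% to 20.4% between those times, and the chain time constant turns that into a gain of 13.6% in chains, where the flask shows 13.3%. The neighbouring flask, with 0.040 M of initiator, stretches the constant to 14.6 min. Its free monomer falls from the full charge to 29.4% in 8.0 min, so the same reckoning gives 31.5% in chains. That neighbouring flask holds 28.3%, an average chain of 21.3.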